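The target is cut at both bonds of C4, the carbonyl carbon of ring C: C4–C4a to ring A and C3–C4 to the carbon that carries ring B. Because C4 sits between these two carbons, carbon monoxide can deliver it while palladium joins a ring A aryl iodide to a ring B benzylzinc chloride, so one operation gives the fully protected deoxybenzoin without closing a ring. The iodide is phloroglucinol-derived, with methoxymethyl (MOM) ethers on all three oxygens. The zinc reagent is a 2,4-bis(methoxymethoxy)benzyl unit whose 1,1-dimethylallyl group at C5' is set by an aromatic Claisen rearrangement. Chelation-guided unmasking of one ortho phenol, closure of ring C through C2 and acetal removal complete the route.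

Key step: step 10

Remark: the target is achiral, so no stereocentre has to be set; isoflavone numbering is used (O1, C2, C3, C4, C4a, C5–C8, C8a; ring B primed).

Remark: since carbon monoxide supplies C4, ring B must enter as a one-carbon benzyl unit; it is therefore built from a benzaldehyde and not from an arylacetic acid, which would bring one carbon too many.

**Ring A (steps 1–2)**

Step 1
Reactants: 1 phloroglucinol
Product: 2 1,3,5-tris(methoxymethoxy)benzene
Conditions: NaH (3.3 equiv), MOMCl (3.3 equiv), DMF, 0 °C to rt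
Reagents that add atoms: chloromethyl methyl ether (MOMCl), COCCl
Why: Williamson-type O-alkylation of the triphenoxide with a hard α-chloro ether should give the tris-acetal, which is stable to the organolithium, organozinc and palladium chemistry that follows.

Step 2
Reactants: 2 1,3,5-tris(methoxymethoxy)benzene
Product: 4 2-iodo-1,3,5-tris(methoxymethoxy)benzene, via aryllithium 3 (not isolated)
Conditions: n-BuLi (1.1 equiv), THF, 0 °C; then I2, THF, −78 °C to rt
Reagents that add atoms: iodine, II
Why: Directed ortho-metalation at one of three equivalent ring positions, each flanked by two coordinating OMOM groups, followed by iodinolysis of the C–Li bond, should give the mono-iodide only.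

**Ring B (steps 3–9)**

Step 3
Reactants: 5 2,4-dihydroxybenzaldehyde
Product: 6 2-hydroxy-4-[(3-methylbut-2-en-1-yl)oxy]benzaldehyde
Conditions: prenyl bromide (1.05 equiv), K2CO3 (1.1 equiv), acetone, rt
Reagents that add atoms: 1-bromo-3-methylbut-2-ene (prenyl bromide), CC(C)=CCBr
Why: Williamson etherification is selective for the 4-OH, which is the more acidic and is not tied up in the hydrogen bond that holds the 2-OH to the formyl group.

Step 4
Reactants: 6 2-hydroxy-4-[(3-methylbut-2-en-1-yl)oxy]benzaldehyde
Product: 7 2-(methoxymethoxy)-4-[(3-methylbut-2-en-1-yl)oxy]benzaldehyde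
Conditions: NaH (1.2 equiv), MOMCl (1.2 equiv), DMF, 0 °C to rt
Reagents that add atoms: chloromethyl methyl ether (MOMCl), COCCl
Why: O-alkylation of the sodium phenoxide masks the 2-OH and removes the chelate whose bond fixation would otherwise steer the coming rearrangement towards C3.

Step 5
Reactants: 7 2-(methoxymethoxy)-4-[(3-methylbut-2-en-1-yl)oxy]benzaldehyde
Product: 9 4-hydroxy-2-(methoxymethoxy)-5-(2-methylbut-3-en-2-yl)benzaldehyde, via ortho-dienone 8 (not isolated)
Conditions: PhNEt2, 190 °C, sealed tube, Ar, short reaction time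
Reagents that add atoms: none
Why: Aromatic Claisen rearrangement: the [3,3] shift carries the tertiary terminus of the prenyl group to C5, the ortho position that is not squeezed between the two oxygens, and ortho-dienone 8 enolises to the phenol because the formyl-bearing para carbon blocks a following Cope shift; the quaternary carbon formed is not a stereocentre.

Step 6
Reactants: 9 4-hydroxy-2-(methoxymethoxy)-5-(2-methylbut-3-en-2-yl)benzaldehyde
Product: 10 2,4-bis(methoxymethoxy)-5-(2-methylbut-3-en-2-yl)benzaldehyde
Conditions: NaH (1.2 equiv), MOMCl (1.3 equiv), DMF, 0 °C to rt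
Reagents that add atoms: chloromethyl methyl ether (MOMCl), COCCl
Why: O-alkylation of the acidic para-formyl phenoxide with the small MOM electrophile should proceed despite the neighbouring tertiary alkyl group, and it removes the phenol that could later add to the alkene.

Step 7
Reactants: 10 2,4-bis(methoxymethoxy)-5-(2-methylbut-3-en-2-yl)benzaldehyde
Product: 11 [2,4-bis(methoxymethoxy)-5-(2-methylbut-3-en-2-yl)phenyl]methanol
Conditions: NaBH4, MeOH, 0 °C
Reagents that add atoms: none
Why: Hydride reduction of the aldehyde is chemoselective and leaves the acetals and the terminal alkene untouched.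

Step 8
Reactants: 11 [2,4-bis(methoxymethoxy)-5-(2-methylbut-3-en-2-yl)phenyl]methanol
Product: 13 1-(chloromethyl)-2,4-bis(methoxymethoxy)-5-(2-methylbut-3-en-2-yl)benzene, via benzylic mesylate 12 (not isolated)
Conditions: MsCl (1.2 equiv), Et3N (1.5 equiv), LiCl (3 equiv), THF, 0 °C to rt; used without chromatography
Reagents that add atoms: lithium chloride, [Li+].[Cl-]
Why: Sulfonylation followed by chloride displacement at the activated benzylic carbon runs under basic, acid-free conditions, so the MOM acetals and the electron-rich benzylic chloride should survive.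

Step 9
Reactants: 13 1-(chloromethyl)-2,4-bis(methoxymethoxy)-5-(2-methylbut-3-en-2-yl)benzene
Product: 14 [2,4-bis(methoxymethoxy)-5-(2-methylbut-3-en-2-yl)benzyl]zinc chloride (THF solution containing LiCl)
Conditions: Zn dust (1.5 equiv, activated with BrCH2CH2Br and Me3SiCl), LiCl (1.5 equiv), THF, 25 °C; solution filtered, titrated with I2 and used directly
Reagents that add atoms: zinc, [Zn]
Why: LiCl-mediated direct insertion of zinc metal into the benzylic C–Cl bond is a known route to benzylic zinc chlorides, with LiCl keeping the reagent in solution and Wurtz coupling low.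

**Coupling and endgame (steps 10–13)**

Step 10
Reactants: 4 2-iodo-1,3,5-tris(methoxymethoxy)benzene; 14 [2,4-bis(methoxymethoxy)-5-(2-methylbut-3-en-2-yl)benzyl]zinc chloride; 15 carbon monoxide
Product: 16 2-[2,4-bis(methoxymethoxy)-5-(2-methylbut-3-en-2-yl)phenyl]-1-[2,4,6-tris(methoxymethoxy)phenyl]ethanone
Conditions: Pd(PPh3)4 (5 mol %), CO (3 bar), THF, 50 °C; 14 (1.3 equiv) added by syringe pump over 4 h
Reagents that add atoms: none
Why: Zerovalent palladium inserts into the C–I bond of 4, CO then undergoes migratory insertion to give an aroyl complex of divalent palladium (this forms C4–C4a), the benzyl group of 14 passes from zinc to palladium, and reductive elimination forms C3–C4 and returns the catalyst. The closest known reaction type is the carbonylative Negishi coupling of aryl iodides with alkyl- and benzylzinc halides to unsymmetrical ketones, which is also known for aryl iodides with two ortho substituents. No ring is closed and no stereocentre is created. The selectivity needed is ketone over the diarylmethane of direct coupling: the two ortho OMOM groups of 4 crowd the aryl–palladium bond, which slows transmetalation at that stage yet favours migration of the electron-rich aryl group onto CO, and CO pressure with slow addition of 14 reinforces this order of events. The neutral, aprotic medium should leave the five acetals and the terminal alkene untouched, and neither arene carries a second carbon–halogen bond that could compete.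

Step 11
Reactants: 16 2-[2,4-bis(methoxymethoxy)-5-(2-methylbut-3-en-2-yl)phenyl]-1-[2,4,6-tris(methoxymethoxy)phenyl]ethanone
Product: 17 2-[2,4-bis(methoxymethoxy)-5-(2-methylbut-3-en-2-yl)phenyl]-1-[2-hydroxy-4,6-bis(methoxymethoxy)phenyl]ethanone
Conditions: MgBr2·OEt2 (2 equiv), Et2O/CH2Cl2, 0 °C to rt; sat. aq. NH4Cl
Reagents that add atoms: none
Why: Chelation-controlled acetal cleavage: magnesium bridges the ketone oxygen and one flanking OMOM oxygen in a six-membered chelate and bromide removes that methoxymethyl group, after which the magnesium phenoxide stays bound to the carbonyl and shields the second ortho acetal, while the C7 and ring B acetals cannot form such a chelate.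

Step 12
Reactants: 17 2-[2,4-bis(methoxymethoxy)-5-(2-methylbut-3-en-2-yl)phenyl]-1-[2-hydroxy-4,6-bis(methoxymethoxy)phenyl]ethanone
Product: 19 3-[2,4-bis(methoxymethoxy)-5-(2-methylbut-3-en-2-yl)phenyl]-5,7-bis(methoxymethoxy)-4H-chromen-4-one, via enaminone 18 (not isolated)
Conditions: Me2NCH(OMe)2 (3 equiv), toluene, 90 °C
Reagents that add atoms: N,N-dimethylformamide dimethyl acetal, COC(OC)N(C)C
Why: Condensation at the doubly activated methylene C3 gives the enaminone, whose β-carbon (C2) is attacked by the only free phenol with loss of dimethylamine (addition–elimination), the standard one-carbon closure of 2-hydroxydeoxybenzoins to isoflavones; ring B cannot compete because its oxygens are still protected.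

Step 13
Reactants: 19 3-[2,4-bis(methoxymethoxy)-5-(2-methylbut-3-en-2-yl)phenyl]-5,7-bis(methoxymethoxy)-4H-chromen-4-one
Product: 20 3-[2,4-dihydroxy-5-(2-methylbut-3-en-2-yl)phenyl]-5,7-dihydroxy-4H-chromen-4-one
Conditions: HCl (3 M aq., excess), MeOH/THF, 40 °C
Reagents that add atoms: none
Why: Acid-catalysed transacetalisation to methanol removes all four MOM groups under conditions too mild to protonate the monosubstituted alkene, and the isoflavone carbonyl is no longer prone to furan formation with the 2'-OH.

**Compound list**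

1 | phloroglucinol (benzene-1,3,5-triol) | Oc1cc(O)cc(O)c1 | starting material
2 | 1,3,5-tris(methoxymethoxy)benzene | COCOc1cc(OCOC)cc(OCOC)c1 | intermediate
3 | [2,4,6-tris(methoxymethoxy)phenyl]lithium | [Li]c1c(OCOC)cc(OCOC)cc1OCOC | intermediate (not isolated)
4 | 2-iodo-1,3,5-tris(methoxymethoxy)benzene | COCOc1cc(OCOC)c(I)c(OCOC)c1 | intermediate
5 | 2,4-dihydroxybenzaldehyde | O=Cc1ccc(O)cc1O | starting material
6 | 2-hydroxy-4-[(3-methylbut-2-en-1-yl)oxy]benzaldehyde | CC(C)=CCOc1ccc(C=O)c(O)c1 | intermediate
7 | 2-(methoxymethoxy)-4-[(3-methylbut-2-en-1-yl)oxy]benzaldehyde | CC(C)=CCOc1ccc(C=O)c(OCOC)c1 | intermediate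
8 | 6-(methoxymethoxy)-3-(2-methylbut-3-en-2-yl)-4-oxocyclohexa-1,5-diene-1-carbaldehyde (racemic, transient) | C=CC(C)(C)C1C=C(C=O)C(OCOC)=CC1=O | intermediate (not isolated)
9 | 4-hydroxy-2-(methoxymethoxy)-5-(2-methylbut-3-en-2-yl)benzaldehyde | C=CC(C)(C)c1cc(C=O)c(OCOC)cc1O | intermediate
10 | 2,4-bis(methoxymethoxy)-5-(2-methylbut-3-en-2-yl)benzaldehyde | C=CC(C)(C)c1cc(C=O)c(OCOC)cc1OCOC | intermediate
11 | [2,4-bis(methoxymethoxy)-5-(2-methylbut-3-en-2-yl)phenyl]methanol | C=CC(C)(C)c1cc(CO)c(OCOC)cc1OCOC | intermediate
12 | [2,4-bis(methoxymethoxy)-5-(2-methylbut-3-en-2-yl)phenyl]methyl methanesulfonate | C=CC(C)(C)c1cc(COS(C)(=O)=O)c(OCOC)cc1OCOC | intermediate (not isolated)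
13 | 1-(chloromethyl)-2,4-bis(methoxymethoxy)-5-(2-methylbut-3-en-2-yl)benzene | C=CC(C)(C)c1cc(CCl)c(OCOC)cc1OCOC | intermediate
14 | [2,4-bis(methoxymethoxy)-5-(2-methylbut-3-en-2-yl)benzyl]zinc chloride | C=CC(C)(C)c1cc(C[Zn]Cl)c(OCOC)cc1OCOC | intermediate (kept in solution)
15 | carbon monoxide | [C-]#[O+] | starting material
16 | 2-[2,4-bis(methoxymethoxy)-5-(2-methylbut-3-en-2-yl)phenyl]-1-[2,4,6-tris(methoxymethoxy)phenyl]ethanone | C=CC(C)(C)c1cc(CC(=O)c2c(OCOC)cc(OCOC)cc2OCOC)c(OCOC)cc1OCOC | intermediate
17 | 2-[2,4-bis(methoxymethoxy)-5-(2-methylbut-3-en-2-yl)phenyl]-1-[2-hydroxy-4,6-bis(methoxymethoxy)phenyl]ethanone | C=CC(C)(C)c1cc(CC(=O)c2c(O)cc(OCOC)cc2OCOC)c(OCOC)cc1OCOC | intermediate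
18 | 2-[2,4-bis(methoxymethoxy)-5-(2-methylbut-3-en-2-yl)phenyl]-3-(dimethylamino)-1-[2-hydroxy-4,6-bis(methoxymethoxy)phenyl]prop-2-en-1-one (alkene geometry not defined, either isomer cyclises) | C=CC(C)(C)c1cc(C(=CN(C)C)C(=O)c2c(O)cc(OCOC)cc2OCOC)c(OCOC)cc1OCOC | intermediate (not isolated)
19 | 3-[2,4-bis(methoxymethoxy)-5-(2-methylbut-3-en-2-yl)phenyl]-5,7-bis(methoxymethoxy)-4H-chromen-4-one | C=CC(C)(C)c1cc(-c2coc3cc(OCOC)cc(OCOC)c3c2=O)c(OCOC)cc1OCOC | intermediate
20 | 3-[2,4-dihydroxy-5-(2-methylbut-3-en-2-yl)phenyl]-5,7-dihydroxy-4H-chromen-4-one | C=CC(C)(C)c1cc(-c2coc3cc(O)cc(O)c3c2=O)c(O)cc1O | target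

**Step count**

Total: 13 steps (ring A, steps 1–2; ring B, steps 3–9; coupling, step 10; endgame, steps 11–13).
Longest linear sequence: 11 steps (steps 3–13).

**Steps most likely to fail**

1. Step 10. Transmetalation may outrun CO insertion, so that aryl and benzyl couple directly without the carbonyl. The zinc reagent may also homocouple or be protonated, or oxidative addition at the crowded, electron-rich iodide may stall. The fallback sets out from 2 (through aryllithium 3) and from 14 and returns at 16. Aryllithium 3 is quenched with DMF to give 2,4,6-tris(methoxymethoxy)benzaldehyde F1. Zinc reagent 14 is added to the aldehyde (THF, 25 °C, MgCl2 as additive if the addition is slow) to give racemic 2-[2,4-bis(methoxymethoxy)-5-(2-methylbut-3-en-2-yl)phenyl]-1-[2,4,6-tris(methoxymethoxy)phenyl]ethanol F2. Oxidation with Dess–Martin periodinane (NaHCO3, CH2Cl2) then gives ketone 16, so the carbonyl carbon comes from DMF and not from CO.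

2. Step 5. The prenyl group may migrate partly to C3, be lost by thermal ether cleavage, or rearrange further (abnormal Claisen shift or ring closure of the new phenol onto the alkene) at the temperature required. The fallback builds the quaternary carbon by enolate arylation; it sets out from 5 and returns at 11.
   - Bromination of 5 (Br2, AcOH, rt) should give 5-bromo-2,4-dihydroxybenzaldehyde F3.
   - NaH/MOMCl gives 5-bromo-2,4-bis(methoxymethoxy)benzaldehyde F4.
   - NaBH4 gives [5-bromo-2,4-bis(methoxymethoxy)phenyl]methanol F5.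
   - TBSCl/imidazole gives {[5-bromo-2,4-bis(methoxymethoxy)phenyl]methoxy}(tert-butyl)dimethylsilane F6.
   - Palladium-catalysed α-arylation of isobutyronitrile (Pd(OAc)2, rac-BINAP, NaN(SiMe3)2, toluene, 100 °C) gives 2-[5-({[tert-butyl(dimethyl)silyl]oxy}methyl)-2,4-bis(methoxymethoxy)phenyl]-2-methylpropanenitrile F7.
   - i-Bu2AlH (toluene, −78 °C, then wet silica gel) gives 2-[5-({[tert-butyl(dimethyl)silyl]oxy}methyl)-2,4-bis(methoxymethoxy)phenyl]-2-methylpropanal F8.
   - Wittig methylenation (Ph3PCH3Br, KOt-Bu, THF) gives tert-butyl{[2,4-bis(methoxymethoxy)-5-(2-methylbut-3-en-2-yl)phenyl]methoxy}dimethylsilane F9.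
   - Bu4NF (THF) frees alcohol 11.

3. Step 11. More than one acetal may be lost. If a ring B acetal is cleaved, the freed 2'-phenol can condense with the ketone to a benzofuran. Cleavage may also be sluggish because the doubly ortho-substituted carbonyl is twisted and chelates poorly. The fallback reverses the order of events; it sets out from 16 and returns at 19. Ketone 16 is condensed first with Me2NCH(OMe)2 (neat, 100 °C) to give 2-[2,4-bis(methoxymethoxy)-5-(2-methylbut-3-en-2-yl)phenyl]-3-(dimethylamino)-1-[2,4,6-tris(methoxymethoxy)phenyl]prop-2-en-1-one F10. Its vinylogous amide carbonyl is a much stronger donor, so MgBr2·OEt2 (Et2O/CH2Cl2, rt) should cleave one flanking acetal. The phenoxide so formed is trapped at once by addition to C2 and loss of dimethylamine, which gives isoflavone 19 directly.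

**Further compounds**

F1 | step 10 | 2,4,6-tris(methoxymethoxy)benzaldehyde | O=Cc1c(OCOC)cc(OCOC)cc1OCOC
F2 | step 10 | 2-[2,4-bis(methoxymethoxy)-5-(2-methylbut-3-en-2-yl)phenyl]-1-[2,4,6-tris(methoxymethoxy)phenyl]ethanol (racemic) | C=CC(C)(C)c1cc(CC(O)c2c(OCOC)cc(OCOC)cc2OCOC)c(OCOC)cc1OCOC
F3 | step 5 | 5-bromo-2,4-dihydroxybenzaldehyde | O=Cc1cc(Br)c(O)cc1O
F4 | step 5 | 5-bromo-2,4-bis(methoxymethoxy)benzaldehyde | O=Cc1cc(Br)c(OCOC)cc1OCOC
F5 | step 5 | [5-bromo-2,4-bis(methoxymethoxy)phenyl]methanol | OCc1cc(Br)c(OCOC)cc1OCOC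
F6 | step 5 | {[5-bromo-2,4-bis(methoxymethoxy)phenyl]methoxy}(tert-butyl)dimethylsilane | CC(C)(C)[Si](C)(C)OCc1cc(Br)c(OCOC)cc1OCOC
F7 | step 5 | 2-[5-({[tert-butyl(dimethyl)silyl]oxy}methyl)-2,4-bis(methoxymethoxy)phenyl]-2-methylpropanenitrile | CC(C)(C#N)c1cc(CO[Si](C)(C)C(C)(C)C)c(OCOC)cc1OCOC
F8 | step 5 | 2-[5-({[tert-butyl(dimethyl)silyl]oxy}methyl)-2,4-bis(methoxymethoxy)phenyl]-2-methylpropanal | CC(C)(C=O)c1cc(CO[Si](C)(C)C(C)(C)C)c(OCOC)cc1OCOC
F9 | step 5 | tert-butyl{[2,4-bis(methoxymethoxy)-5-(2-methylbut-3-en-2-yl)phenyl]methoxy}dimethylsilane | C=CC(C)(C)c1cc(CO[Si](C)(C)C(C)(C)C)c(OCOC)cc1OCOC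
F10 | step 11 | 2-[2,4-bis(methoxymethoxy)-5-(2-methylbut-3-en-2-yl)phenyl]-3-(dimethylamino)-1-[2,4,6-tris(methoxymethoxy)phenyl]prop-2-en-1-one | C=CC(C)(C)c1cc(C(=CN(C)C)C(=O)c2c(OCOC)cc(OCOC)cc2OCOC)c(OCOC)cc1OCOC
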